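Remark on numbering and assumptions: locants in the three sections are those of the IUPAC name of the target (ring C1–C14 with CO2H on C1; side chain C1′–C7′ attached through C2′ to C8). (−)-Ipc2B(allyl) means the reagent derived from (+)-α-pinene. The C1 centre of 25 (C9 of the target) is formed without control, is drawn unspecified and is erased in step 15.

## Structural features

The target is a C25 carbocyclic acid with one 14-membered ring (C1–C14), three endocyclic trisubstituted alkenes and a single stereocentre, C8 (R), which carries a (2E)-6-methylhepta-2,5-dien-2-yl chain (C1′–C7′). The ring alkenes are C1=C2 (E; CO2H on C1 trans to C3, so ring carbons C3 and C14 are cis), C5=C6 (Z, methyl on C5) and C11=C12 (E, methyl on C11). The chain adds C2′=C3′ (E) and the prenyl terminus C5′=C6′. C8 is allylic to C2′=C3′, lies between the allylic methylene C7 and the unactivated methylene C9, and has no heteroatom nearby to direct its formation or a ring closure. Fragile features are the Z-alkene (acid or radical isomerisation), the conjugated acid (deconjugation through C3 or C14) and the electron-rich polyene (cationic cyclisation in strong acid). The real difficulty is to close an all-carbon 14-membered ring, set C8 absolutely, and keep four trisubstituted alkene geometries. The key step exploits the array C9–C8(H)–C2′(CH3)=C3′(H): a ring C–C bond next to an exocyclic allylic alkene is the product pattern of a [3,3] ester-enolate Claisen rearrangement once C9 carries a temporary carboxyl and C3′ an oxygen. The carbocycle then becomes the contraction product of an 18-membered lactone in which C8 is still an sp2 ring carbon and the stereocentre is stored as a carbinol at C3′.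

## Logic of the disconnections

In one sentence: the 14-membered carbocycle arises by Ireland–Claisen ring contraction of the 18-membered macrolactone 22, whose α-carbon is C9 and in which C8 is an alkene carbon.

28 ⇒ 27 ⇒ 25. No skeletal bond is cut. The C1 acid is masked as its ethyl ester (27) and a carboxyl is added to C9 (25) to create the Claisen retron. The forward demand is a decarboxylation that leaves four alkenes untouched; the C9 radical is secondary, not allylic and has no 5- or 6-exo alkene partner.

25 ⇒ 22 (key). The C8–C9 bond is cut, the carboxyl oxygen is reconnected to C3′ and the alkene moves from C2′=C3′ to C8=C2′. This replaces a 14-membered C–C ring closure by a macrolactonisation, moves the stereocentre to a carbinol carbon, and derives the E-C2′=C3′ geometry from the same event. The forward step must enolise the lactone in the presence of the conjugated ester and rearrange with the C4′ substituent pseudo-equatorial.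

22 ⇒ 20 ⇒ 19. The lactone C–O bond is cut, then the saturated acid is traced back to its methyl ester. The gain is an acyclic chain. The demand is differentiation of a saturated methyl ester from a conjugated, α-branched ethyl ester.

19 ⇒ 12 + 17 (through 18). The C7–C8 bond of the skipped diene is cut between an allylic electrophile (C7 of 12) and an alkenyl metal (C8 of 18). C1′ and the E geometry of C8=C2′ come from syn-carbometalation of the alkyne 17. The demand is coupling at the primary allyl terminus with retention of the Z-C5=C6 geometry.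

17 ⇒ 16 ⇒ 15 ⇒ 13. C5′=C6′ is cut by cross-metathesis logic and C3′–C4′ by carbonyl allylation. The C3′ carbinol, the only source of chirality in the route, is set by a reagent-controlled allylation of 13.

12 ⇒ 7 + 11. C1=C2 is cut as a phosphonate olefination. The demand is E selectivity (ester trans to C3).

11 ⇒ 9 ⇒ 8. The C2 aldehyde comes from oxidative cleavage of the terminal isopropylidene group of 8, which supplies C2–C7 and the Z-C5=C6 alkene ready-made.

7 ⇒ 6 + 5 ⇒ 4 ⇒ 2 ⇒ 1. C1–C14 is cut as an alkylation of 6 by bromide 5. The C9–C10 bond and the E-C11=C12 alkene of 4 come from an orthoester Claisen rearrangement of 2, which also brings in C9 with its temporary carboxyl carbon. C11–C12 is cut as an alkenyl addition to aldehyde 1.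

## Other disconnections considered

Alternative 1: Cut C1=C2 and close the ring by an intramolecular Horner–Wadsworth–Emmons reaction of the seco aldehyde–phosphonate A1. This is the first idea that comes to mind and the ring closure itself is plausible. It was not chosen because the olefination solves only the ring closure. C8 and the E-C2′=C3′ alkene would have to be built beforehand by a separate asymmetric sequence, and the E/Z outcome at C1=C2 would depend on ring strain in the closing step and not on a predictable acyclic preference. The chosen plan sets ring, stereocentre and side-chain geometry in one step.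

Alternative 2: Cut C3–C4 and join two carbons of like polarity by a nickel(0)-mediated reductive coupling of the bis(allylic bromide) A2. This was rejected on mechanistic grounds. Both termini pass through π-allyl–nickel species, which can scramble the Z-C5=C6 and the C1=C2 geometries by syn–anti exchange and can couple head-to-tail as well as head-to-head. C8 is again not addressed.

Alternative 3: Cut C5≡C6 and close the ring by alkyne metathesis of the diyne A3 to the cycloalkyne A4, followed by syn-hydrometalation and methylation to install the Z-C5=C6 alkene. Ring closure should be reliable, but the two alkyne carbons of A4 are both flanked by CH2CH2 and nearly equivalent. With no directing hydroxyl there is no reason to expect the methyl to go selectively to C5. The sequence also costs more steps after ring closure and leaves C8 to be made separately.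

Key step: step 14

## Route

Step 1
Reactants: 1 3-[(tert-butyldimethylsilyl)oxy]propanal
Product: 2 5-[(tert-butyldimethylsilyl)oxy]-2-methylpent-1-en-3-ol (racemic)
Conditions: CH2=C(CH3)MgBr, THF, −78 → 0 °C; aq. NH4Cl
Reagents that add atoms: isopropenylmagnesium bromide, CC(=C)[Mg]Br
Why: 1,2-addition of the alkenyl Grignard reagent to the aldehyde; the carbinol centre is racemic by design because it is destroyed in step 2.

Step 2
Reactants: 2 5-[(tert-butyldimethylsilyl)oxy]-2-methylpent-1-en-3-ol
Product: 4 methyl (4E)-7-[(tert-butyldimethylsilyl)oxy]-4-methylhept-4-enoate, via mixed ketene acetal 3 (not isolated)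
Conditions: MeC(OMe)3, EtCO2H (cat.), toluene, 110 °C, MeOH distilled off
Reagents that add atoms: trimethyl orthoacetate, COC(C)(OC)OC
Why: Johnson–Claisen rearrangement: orthoester exchange and loss of methanol give ketene acetal 3, which rearranges through a chair with the CH2CH2OTBS group pseudo-equatorial, so the new trisubstituted alkene should be E. The step also brings in the future C9 with its carboxyl carbon.

Step 3
Reactants: 4 methyl (4E)-7-[(tert-butyldimethylsilyl)oxy]-4-methylhept-4-enoate
Product: 5 methyl (4E)-7-bromo-4-methylhept-4-enoate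
Conditions: Ph3PBr2, CH2Cl2, 0 °C → rt
Reagents that add atoms: triphenylphosphine dibromide, BrP(Br)(c1ccccc1)(c1ccccc1)c1ccccc1
Why: Direct conversion of a primary silyl ether into the bromide by a bromophosphonium salt (oxyphosphonium formation, then SN2 by bromide); the ester and the alkene are inert and no geometry is touched.

Step 4
Reactants: 5 methyl (4E)-7-bromo-4-methylhept-4-enoate; 6 triethyl phosphonoacetate
Product: 7 1-ethyl 9-methyl (5E)-2-(diethoxyphosphoryl)-6-methylnon-5-enedioate
Conditions: NaH, DMF, 0 °C; then 5, NaI (cat.), 50 °C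
Reagents that add atoms: none
Why: SN2 C-alkylation of the soft, weakly basic phosphonoacetate anion by the primary bromide, with iodide catalysis to outrun E2; the methyl ester α-protons are far less acidic and stay untouched.

Step 5
Reactants: 8 neryl acetate
Product: 9 (2Z)-5-(3,3-dimethyloxiran-2-yl)-3-methylpent-2-en-1-yl acetate (racemic)
Conditions: mCPBA, NaHCO3, CH2Cl2, 0 °C
Reagents that add atoms: 3-chloroperoxybenzoic acid, OOC(=O)c1cccc(Cl)c1
Why: Prilezhaev epoxidation; the remote trisubstituted alkene is more electron-rich than the one deactivated by the allylic acetoxy group and should react selectively.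

Step 6
Reactants: 9 (2Z)-5-(3,3-dimethyloxiran-2-yl)-3-methylpent-2-en-1-yl acetate
Product: 11 (2Z)-3-methyl-6-oxohex-2-en-1-yl acetate, via vicinal diol 10 (not isolated)
Conditions: H5IO6, THF/H2O, 0 °C → rt
Reagents that add atoms: none
Why: Epoxide hydrolysis to diol 10 and periodate glycol cleavage in one pot; the Z-alkene and the allylic acetate are not affected.

Step 7
Reactants: 7 1-ethyl 9-methyl (5E)-2-(diethoxyphosphoryl)-6-methylnon-5-enedioate; 11 (2Z)-3-methyl-6-oxohex-2-en-1-yl acetate
Product: 12 methyl (4E,8E,12Z)-14-(acetyloxy)-8-(ethoxycarbonyl)-4,12-dimethyltetradeca-4,8,12-trienoate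
Conditions: NaH, THF, 0 °C; then 11, 0 °C → rt
Reagents that add atoms: none
Why: Horner–Wadsworth–Emmons olefination; the phosphonoacetate C–H is the most acidic site, and reversible addition followed by syn-elimination favours the (E)-enoate with the ester trans to the β-alkyl group. A minor (Z)-isomer should be separable.

Step 8
Reactants: 13 3-(trimethylsilyl)prop-2-ynal
Product: 15 (3S)-1-(trimethylsilyl)hex-5-en-1-yn-3-ol, via borinate ester 14 (not isolated)
Conditions: (−)-Ipc2B(allyl), Et2O, −78 °C; then HOCH2CH2NH2, rt
Reagents that add atoms: (−)-B-allylbis[(1R,2S,3R,5R)-isopinocampheyl]borane, C[C@H]1[C@@H](C[C@@H]2C[C@H]1C2(C)C)B(CC=C)[C@@H]1C[C@@H]2C[C@H]([C@H]1C)C2(C)C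
Why: Brown allylation: allyl transfer through a closed chair transition state in which the isopinocampheyl groups from (+)-α-pinene direct attack to the Si face of the ynal, which should give the (S)-carbinol (future C3′). The non-oxidative ethanolamine work-up spares the C–Si bond.

Step 9
Reactants: 15 (3S)-1-(trimethylsilyl)hex-5-en-1-yn-3-ol
Product: 16 (3S)-6-methyl-1-(trimethylsilyl)hept-5-en-1-yn-3-ol
Conditions: Grubbs II (3 mol %), 2-methylbut-2-ene/CH2Cl2, 35 °C
Reagents that add atoms: 2-methylbut-2-ene, CC=C(C)C
Why: Olefin cross-metathesis of the terminal alkene with 2-methylbut-2-ene installs the isopropylidene terminus; the silyl-capped alkyne and the carbinol centre are not involved.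

Step 10
Reactants: 16 (3S)-6-methyl-1-(trimethylsilyl)hept-5-en-1-yn-3-ol
Product: 17 (3S)-6-methylhept-5-en-1-yn-3-ol
Conditions: K2CO3 (0.2 equiv), MeOH, rt
Reagents that add atoms: none
Why: Methanolysis of the alkynyl–silicon bond under mild base; the propargylic stereocentre cannot epimerise under these conditions.

Step 11
Reactants: 17 (3S)-6-methylhept-5-en-1-yn-3-ol; 12 methyl (4E,8E,12Z)-14-(acetyloxy)-8-(ethoxycarbonyl)-4,12-dimethyltetradeca-4,8,12-trienoate
Product: 19 methyl (4E,8E,12Z,15E,17S)-8-(ethoxycarbonyl)-17-hydroxy-4,12,16,20-tetramethylhenicosa-4,8,12,15,19-pentaenoate, via alkenylalane 18 (not isolated)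
Conditions: Me3Al (3 equiv), Cp2ZrCl2 (0.25 equiv), CH2Cl2, 0 °C → rt, excess Me3Al removed in vacuo; then 12, Pd(PPh3)4 (5 mol %), THF, rt; aq. Rochelle salt
Reagents that add atoms: trimethylaluminium, C[Al](C)C
Why: Negishi zirconium-catalysed carboalumination adds CH3 and Al syn across the alkyne with Al on the terminal carbon, giving (E)-alkenylalane 18 with the hydroxyl carried as its aluminium alkoxide. Palladium-catalysed alkenyl–allyl coupling with allylic acetate 12 should then join the alkenyl carbon to the primary allyl terminus with retention of both alkene geometries, because the 3,3-disubstituted π-allyl terminus resists syn–anti exchange. The carbinol stereocentre is untouched.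

Step 12
Reactants: 19 methyl (4E,8E,12Z,15E,17S)-8-(ethoxycarbonyl)-17-hydroxy-4,12,16,20-tetramethylhenicosa-4,8,12,15,19-pentaenoate
Product: 20 (4E,8E,12Z,15E,17S)-8-(ethoxycarbonyl)-17-hydroxy-4,12,16,20-tetramethylhenicosa-4,8,12,15,19-pentaenoic acid
Conditions: LiOH·H2O (1.2 equiv), THF/MeOH/H2O, 0 °C; then 0.5 M HCl to pH 4, 0 °C
Reagents that add atoms: lithium hydroxide, [Li+].[OH-]
Why: Saponification; the unhindered saturated methyl ester should be attacked much faster than the α-branched conjugated ethyl ester, and mild acidification avoids ionising the allylic alcohol.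

Step 13
Reactants: 20 (4E,8E,12Z,15E,17S)-8-(ethoxycarbonyl)-17-hydroxy-4,12,16,20-tetramethylhenicosa-4,8,12,15,19-pentaenoic acid
Product: 22 ethyl (5E,9E,13Z,16E,18S)-5,13,17-trimethyl-18-(3-methylbut-2-en-1-yl)-2-oxo-1-oxacyclooctadeca-5,9,13,16-tetraene-9-carboxylate, via mixed anhydride 21 (not isolated)
Conditions: 2,4,6-Cl3C6H2COCl, Et3N, THF, rt; then slow addition to DMAP, toluene, 60 °C (about 1 mM)
Reagents that add atoms: none
Why: Yamaguchi macrolactonisation via mixed anhydride 21 and an acylpyridinium under high dilution; an 18-membered lactone from a flexible chain is far easier to close than a 14-membered carbocycle, and the carbinol configuration is retained because only the acyl–oxygen bond is formed.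

Step 14
Reactants: 22 ethyl (5E,9E,13Z,16E,18S)-5,13,17-trimethyl-18-(3-methylbut-2-en-1-yl)-2-oxo-1-oxacyclooctadeca-5,9,13,16-tetraene-9-carboxylate
Product: 25 (1RS,3E,7E,11Z,14S)-7-(ethoxycarbonyl)-3,11-dimethyl-14-[(2E)-6-methylhepta-2,5-dien-2-yl]cyclotetradeca-3,7,11-triene-1-carboxylic acid, via silyl ketene acetal 23 (not isolated), via trimethylsilyl ester 24 (not isolated)
Conditions: TMSCl/Et3N, THF, −78 °C; LDA (1.1 equiv), −78 °C → rt → 60 °C; then dilute aq. HCl (pH 3), 0 °C
Reagents that add atoms: none
Why: Ireland–Claisen rearrangement run as a ring contraction of a macrolactone, a known reaction type: kinetic deprotonation of the lactone α-CH2 (future C9) with TMSCl present gives silyl ketene acetal 23, whose O–C(=C9)–O–C3′–C2′=C8 array undergoes a concerted suprafacial [3,3] shift on warming, forming C8–C9, breaking C3′–O and moving the alkene to C2′=C3′; work-up cleaves silyl ester 24. The 14-membered carbocycle is closed by transannular bond formation inside the 18-membered ring through a six-membered chair- or boat-like pericyclic array (18 → 14 contraction, with the carboxyl carbon and the C2′–C3′ pair expelled from the ring), not by an end-to-end cyclisation. C8 is set by 1,3-chirality transfer from the (S)-carbinol C3′ across the (E)-C8=C2′ alkene: with the C4′ methylene pseudo-equatorial (avoiding the 1,3-diaxial contact with OSiMe3) the new bond is delivered to the face of C8 from which oxygen departs, which gives (R) at C8 of the target, written (14S) in 25 only because the neighbouring carboxyl changes the CIP order. Chair and boat arrays deliver the same face, so the result does not depend on ketene acetal geometry. The same pseudo-equatorial preference sets (E)-C2′=C3′, as in the classical Claisen syntheses of trisubstituted alkenes from 2-methylallyl carbinols. The new centre at C9 is uncontrolled and irrelevant because step 15 removes it. The selectivity needed is enolisation of the saturated lactone over γ-deprotonation or conjugate attack at the α-branched conjugated ethyl ester; it should be secured by the higher kinetic acidity of the saturated ester α-protons, a small excess of base only, and the internal TMSCl quench.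

Step 15
Reactants: 25 (1RS,3E,7E,11Z,14S)-7-(ethoxycarbonyl)-3,11-dimethyl-14-[(2E)-6-methylhepta-2,5-dien-2-yl]cyclotetradeca-3,7,11-triene-1-carboxylic acid
Product: 27 ethyl (1E,5Z,8R,11E)-5,11-dimethyl-8-[(2E)-6-methylhepta-2,5-dien-2-yl]cyclotetradeca-1,5,11-triene-1-carboxylate, via thiohydroxamate ester 26 (not isolated)
Conditions: N-hydroxypyridine-2-thione, DCC, DMAP (cat.), CH2Cl2, rt, dark; then t-BuSH (excess), hν (W lamp), 0 °C → rt
Reagents that add atoms: none
Why: Barton reductive decarboxylation: ester 26 fragments in a radical chain to CO2 and a secondary C-radical at the former α-carbon, which the thiol should reduce faster than any rearrangement (not allylic, no 5- or 6-exo alkene partner). This erases the uncontrolled centre and leaves the ring CH2; the conjugated ester is inert.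

Step 16
Reactants: 27 ethyl (1E,5Z,8R,11E)-5,11-dimethyl-8-[(2E)-6-methylhepta-2,5-dien-2-yl]cyclotetradeca-1,5,11-triene-1-carboxylate
Product: 28 (1E,5Z,8R,11E)-5,11-dimethyl-8-[(2E)-6-methylhepta-2,5-dien-2-yl]cyclotetradeca-1,5,11-triene-1-carboxylic acid
Conditions: LiOH (excess), THF/MeOH/H2O, 50 °C; then dilute HCl to pH 3, 0 °C
Reagents that add atoms: lithium hydroxide, [Li+].[OH-]
Why: Saponification of the hindered conjugated ester needs heating but touches no stereocentre; hydroxide is not basic enough to deconjugate the enoate, and mild acidification liberates the target acid.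

## Compound list

1 | 3-[(tert-butyldimethylsilyl)oxy]propanal | CC(C)(C)[Si](C)(C)OCCC=O | starting material
2 | 5-[(tert-butyldimethylsilyl)oxy]-2-methylpent-1-en-3-ol (racemic) | CC(=C)C(O)CCO[Si](C)(C)C(C)(C)C | intermediate
3 | tert-butyl({3-[(1-methoxyethenyl)oxy]-4-methylpent-4-en-1-yl}oxy)dimethylsilane (mixed ketene acetal) | C=C(OC)OC(CCO[Si](C)(C)C(C)(C)C)C(C)=C | intermediate (not isolated)
4 | methyl (4E)-7-[(tert-butyldimethylsilyl)oxy]-4-methylhept-4-enoate | COC(=O)CC/C(C)=C/CCO[Si](C)(C)C(C)(C)C | intermediate
5 | methyl (4E)-7-bromo-4-methylhept-4-enoate | COC(=O)CC/C(C)=C/CCBr | intermediate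
6 | triethyl phosphonoacetate | CCOC(=O)CP(=O)(OCC)OCC | starting material
7 | 1-ethyl 9-methyl (5E)-2-(diethoxyphosphoryl)-6-methylnon-5-enedioate | CCOC(=O)C(CC/C=C(\C)CCC(=O)OC)P(=O)(OCC)OCC | intermediate
8 | neryl acetate, (2Z)-3,7-dimethylocta-2,6-dien-1-yl acetate | CC(C)=CCC/C(C)=C\COC(C)=O | starting material
9 | (2Z)-5-(3,3-dimethyloxiran-2-yl)-3-methylpent-2-en-1-yl acetate (racemic) | CC1(C)OC1CC/C(C)=C\COC(C)=O | intermediate
10 | (2Z)-6,7-dihydroxy-3,7-dimethyloct-2-en-1-yl acetate (racemic) | CC(C)(O)C(O)CC/C(C)=C\COC(C)=O | intermediate (not isolated)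
11 | (2Z)-3-methyl-6-oxohex-2-en-1-yl acetate | O=CCC/C(C)=C\COC(C)=O | intermediate
12 | methyl (4E,8E,12Z)-14-(acetyloxy)-8-(ethoxycarbonyl)-4,12-dimethyltetradeca-4,8,12-trienoate | COC(=O)CC/C(C)=C/CC/C(C(=O)OCC)=C\CC/C(C)=C\COC(C)=O | intermediate
13 | 3-(trimethylsilyl)prop-2-ynal | C[Si](C)(C)C#CC=O | starting material
14 | (3S)-1-(trimethylsilyl)hex-5-en-1-yn-3-yl bis[(1R,2S,3R,5R)-isopinocampheyl]borinate | C[C@H]1[C@@H](C[C@@H]2C[C@H]1C2(C)C)B(O[C@@H](CC=C)C#C[Si](C)(C)C)[C@@H]1C[C@@H]2C[C@H]([C@H]1C)C2(C)C | intermediate (not isolated)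
15 | (3S)-1-(trimethylsilyl)hex-5-en-1-yn-3-ol | C[Si](C)(C)C#C[C@@H](O)CC=C | intermediate
16 | (3S)-6-methyl-1-(trimethylsilyl)hept-5-en-1-yn-3-ol | C[Si](C)(C)C#C[C@@H](O)CC=C(C)C | intermediate
17 | (3S)-6-methylhept-5-en-1-yn-3-ol | C#C[C@@H](O)CC=C(C)C | intermediate
18 | {(1E,3S)-3-[(dimethylalumanyl)oxy]-2,6-dimethylhepta-1,5-dien-1-yl}dimethylalumane | C[Al](C)/C=C(\C)[C@@H](O[Al](C)C)CC=C(C)C | intermediate (not isolated)
19 | methyl (4E,8E,12Z,15E,17S)-8-(ethoxycarbonyl)-17-hydroxy-4,12,16,20-tetramethylhenicosa-4,8,12,15,19-pentaenoate | COC(=O)CC/C(C)=C/CC/C(C(=O)OCC)=C\CC/C(C)=C\C/C=C(\C)[C@@H](O)CC=C(C)C | intermediate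
20 | (4E,8E,12Z,15E,17S)-8-(ethoxycarbonyl)-17-hydroxy-4,12,16,20-tetramethylhenicosa-4,8,12,15,19-pentaenoic acid | OC(=O)CC/C(C)=C/CC/C(C(=O)OCC)=C\CC/C(C)=C\C/C=C(\C)[C@@H](O)CC=C(C)C | intermediate
21 | mixed anhydride of 20 with 2,4,6-trichlorobenzoic acid | O=C(CC/C(C)=C/CC/C(C(=O)OCC)=C\CC/C(C)=C\C/C=C(\C)[C@@H](O)CC=C(C)C)OC(=O)c1c(Cl)cc(Cl)cc1Cl | intermediate (not isolated)
22 | ethyl (5E,9E,13Z,16E,18S)-5,13,17-trimethyl-18-(3-methylbut-2-en-1-yl)-2-oxo-1-oxacyclooctadeca-5,9,13,16-tetraene-9-carboxylate | O=C1CC/C(C)=C/CC/C(C(=O)OCC)=C\CC/C(C)=C\C/C=C(\C)[C@H](CC=C(C)C)O1 | intermediate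
23 | ethyl (5E,9E,13Z,16E,18S)-5,13,17-trimethyl-18-(3-methylbut-2-en-1-yl)-2-[(trimethylsilyl)oxy]-1-oxacyclooctadeca-2,5,9,13,16-pentaene-9-carboxylate (ketene acetal geometry open) | C[Si](C)(C)OC1=CC/C(C)=C/CC/C(C(=O)OCC)=C\CC/C(C)=C\C/C=C(\C)[C@H](CC=C(C)C)O1 | intermediate (not isolated)
24 | trimethylsilyl ester of 25 | CC(C)=CC/C=C(\C)[C@H]1C/C=C(/C)CC/C=C(/C(=O)OCC)CC/C=C(\C)CC1C(=O)O[Si](C)(C)C | intermediate (not isolated)
25 | (1RS,3E,7E,11Z,14S)-7-(ethoxycarbonyl)-3,11-dimethyl-14-[(2E)-6-methylhepta-2,5-dien-2-yl]cyclotetradeca-3,7,11-triene-1-carboxylic acid | CC(C)=CC/C=C(\C)[C@H]1C/C=C(/C)CC/C=C(/C(=O)OCC)CC/C=C(\C)CC1C(=O)O | intermediate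
26 | 2-thioxopyridin-1(2H)-yl ester of 25 | CC(C)=CC/C=C(\C)[C@H]1C/C=C(/C)CC/C=C(/C(=O)OCC)CC/C=C(\C)CC1C(=O)ON2C=CC=CC2=S | intermediate (not isolated)
27 | ethyl (1E,5Z,8R,11E)-5,11-dimethyl-8-[(2E)-6-methylhepta-2,5-dien-2-yl]cyclotetradeca-1,5,11-triene-1-carboxylate | CC(C)=CC/C=C(\C)[C@H]1C/C=C(/C)CC/C=C(/C(=O)OCC)CC/C=C(\C)CC1 | intermediate
28 | (1E,5Z,8R,11E)-5,11-dimethyl-8-[(2E)-6-methylhepta-2,5-dien-2-yl]cyclotetradeca-1,5,11-triene-1-carboxylic acid | CC(C)=CC/C=C(\C)[C@H]1C/C=C(/C)CC/C=C(/C(=O)O)CC/C=C(\C)CC1 | target

## Step count and least certain steps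

Total step count: 16. Longest linear sequence: 11 steps (steps 1–4, 7, 11–16).

Step 14 (key step). The most likely failure is loss of chemoselectivity in the enolisation: deprotonation at the γ-positions of the conjugated ethyl ester, or conjugate attack there, would lead to deconjugation or transannular Michael addition instead of the silyl ketene acetal. A sluggish rearrangement through an unfavourable macrocyclic conformation is less likely for an 18-membered ring. The fallback keeps the Claisen chirality transfer but runs it on an acyclic ester without the enoate and closes the ring conventionally. It sets out from 11, 17 and 5 and returns at 27. Aldehyde 11 is protected as (2Z)-6,6-dimethoxy-3-methylhex-2-en-1-yl acetate F1. Alkenylalane 18, made from 17 as in step 11, is coupled with F1 under Pd(PPh3)4 to give (5S,6E,9Z)-13,13-dimethoxy-2,6,10-trimethyltrideca-2,6,9-trien-5-ol F2. Ester 5 is saponified to (4E)-7-bromo-4-methylhept-4-enoic acid F3, and F2 is acylated with F3 (DCC, DMAP) to the allylic ester F4. Acyclic Ireland–Claisen rearrangement of F4 (LDA, TMSCl) should give the branched acid F5 with the same sense of chirality transfer, and Barton decarboxylation should give the bromide F6. Alkylation of 6 with F6 gives the phosphonate acetal F7, mild acid hydrolysis unmasks the seco aldehyde–phosphonate A1, and intramolecular Horner–Wadsworth–Emmons olefination under high dilution (LiCl, DBU) returns to 27.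

Step 11. The one-pot sequence may suffer from incomplete or unselective carboalumination of the free propargylic alcohol, slow oxidative addition of the allylic acetate, or Lewis-acid attack of aluminium species on the esters; geometric leakage at the Z-alkene through the π-allyl is a smaller risk. The fallback changes the metal pair. It sets out from 17 and returns at 19. Stannylcupration of 17 with in situ methylation gives (1E,3S)-2,6-dimethyl-1-(tributylstannyl)hepta-1,5-dien-3-ol F8, which is joined to 12 by a Stille coupling with the allylic acetate (Pd2(dba)3, LiCl, DMF).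

Step 7. Insufficient E selectivity is the main risk, because α-alkyl phosphonoacetates and unbranched aldehydes can give appreciable (Z)-enoate, which would be carried as a ring-geometry error. The fallback replaces the phosphonate by a stabilised phosphorane, which is intrinsically more E-selective. It sets out from 5 and 11 and returns at 12. Bromide 5 alkylates ethyl (triphenylphosphoranylidene)acetate (two equivalents, transylidation) to give the phosphorane F9, and a Wittig reaction of F9 with 11 in warm toluene gives 12.

Step 15. Thiyl radicals add reversibly to alkenes and could isomerise the Z-alkene; a slower hydrogen donor would instead open the way to β-scission or transannular addition of the secondary radical. The fallback avoids thiyl radicals. It sets out from 25 and returns at 27. Acid 25 is converted into its N-acyloxyphthalimide F10 (N-hydroxyphthalimide, DIC), which is reduced with a nickel catalyst, zinc and phenylsilane.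

Step 8. The enantioselectivity of allylboration of a small alkynyl aldehyde may be lower than for alkyl or aryl aldehydes, and any erosion is carried directly into C8. The fallback is a resolution. It sets out from 13 and returns at 15. Addition of allylmagnesium bromide to 13 gives the racemic alcohol F11; lipase-catalysed acylation with vinyl acetate is expected to esterify the (R)-enantiomer to the acetate F12 and leave 15, at the cost of half the material.

## Further compounds

F1 | step 14 | (2Z)-6,6-dimethoxy-3-methylhex-2-en-1-yl acetate | COC(OC)CC/C(C)=C\COC(C)=O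
F2 | step 14 | (5S,6E,9Z)-13,13-dimethoxy-2,6,10-trimethyltrideca-2,6,9-trien-5-ol | COC(OC)CC/C(C)=C\C/C=C(\C)[C@@H](O)CC=C(C)C
F3 | step 14 | (4E)-7-bromo-4-methylhept-4-enoic acid | OC(=O)CC/C(C)=C/CCBr
F4 | step 14 | (5S,6E,9Z)-13,13-dimethoxy-2,6,10-trimethyltrideca-2,6,9-trien-5-yl (4E)-7-bromo-4-methylhept-4-enoate | COC(OC)CC/C(C)=C\C/C=C(\C)[C@H](CC=C(C)C)OC(=O)CC/C(C)=C/CCBr
F5 | step 14 | (2RS,3S,4E)-2-[(2E)-5-bromo-2-methylpent-2-en-1-yl]-3-[(2Z)-6,6-dimethoxy-3-methylhex-2-en-1-yl]-4,8-dimethylnona-4,7-dienoic acid | CC(C)=CC/C=C(\C)[C@@H](C/C=C(/C)CCC(OC)OC)C(C(=O)O)C/C(C)=C/CCBr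
F6 | step 14 | (3E,7R,9Z)-1-bromo-13,13-dimethoxy-4,10-dimethyl-7-[(2E)-6-methylhepta-2,5-dien-2-yl]trideca-3,9-diene | CC(C)=CC/C=C(\C)[C@@H](C/C=C(/C)CCC(OC)OC)CC/C(C)=C/CCBr
F7 | step 14 | ethyl (5E,9R,11Z)-2-(diethoxyphosphoryl)-15,15-dimethoxy-6,12-dimethyl-9-[(2E)-6-methylhepta-2,5-dien-2-yl]pentadeca-5,11-dienoate | CC(C)=CC/C=C(\C)[C@@H](C/C=C(/C)CCC(OC)OC)CC/C(C)=C/CCC(C(=O)OCC)P(=O)(OCC)OCC
F8 | step 11 | (1E,3S)-2,6-dimethyl-1-(tributylstannyl)hepta-1,5-dien-3-ol | CCCC[Sn](CCCC)(CCCC)/C=C(\C)[C@@H](O)CC=C(C)C
F9 | step 7 | 1-ethyl 9-methyl (5E)-6-methyl-2-(triphenyl-λ5-phosphanylidene)non-5-enedioate | CCOC(=O)C(CC/C=C(\C)CCC(=O)OC)=P(c1ccccc1)(c1ccccc1)c1ccccc1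
F10 | step 15 | 1,3-dioxoisoindolin-2-yl ester of 25 | CC(C)=CC/C=C(\C)[C@H]1C/C=C(/C)CC/C=C(/C(=O)OCC)CC/C=C(\C)CC1C(=O)ON3C(=O)c4ccccc4C3=O
F11 | step 8 | rac-1-(trimethylsilyl)hex-5-en-1-yn-3-ol | C[Si](C)(C)C#CC(O)CC=C
F12 | step 8 | (3R)-1-(trimethylsilyl)hex-5-en-1-yn-3-yl acetate | C[Si](C)(C)C#C[C@@H](CC=C)OC(C)=O
A1 | alternative 1 | ethyl (5E,9R,11Z)-2-(diethoxyphosphoryl)-6,12-dimethyl-9-[(2E)-6-methylhepta-2,5-dien-2-yl]-15-oxopentadeca-5,11-dienoate | CC(C)=CC/C=C(\C)[C@@H](C/C=C(/C)CCC=O)CC/C(C)=C/CCC(C(=O)OCC)P(=O)(OCC)OCC
A2 | alternative 2 | ethyl (2E,5E,9R,11Z)-13-bromo-2-(2-bromoethylidene)-6,12-dimethyl-9-[(2E)-6-methylhepta-2,5-dien-2-yl]trideca-5,11-dienoate | CC(C)=CC/C=C(\C)[C@@H](C/C=C(/C)CBr)CC/C(C)=C/CC/C(C(=O)OCC)=C\CBr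
A3 | alternative 3 | ethyl (2E,5E,9R)-2-(hex-4-yn-1-ylidene)-6-methyl-9-[(2E)-6-methylhepta-2,5-dien-2-yl]tridec-5-en-11-ynoate | CC#CC[C@@H](CC/C(C)=C/CC/C(C(=O)OCC)=C\CCC#CC)/C(C)=C/CC=C(C)C
A4 | alternative 3 | ethyl (1E,8R,11E)-11-methyl-8-[(2E)-6-methylhepta-2,5-dien-2-yl]cyclotetradeca-1,11-dien-5-yne-1-carboxylate | CC(C)=CC/C=C(\C)[C@H]1CC#CCC/C=C(/C(=O)OCC)CC/C=C(\C)CC1
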